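## Retrosynthetic overview

1. Militarinone A ⇒ fluoride unmasking of a 2,4-bis[2-(trimethylsilyl)ethoxy]pyridine 1-oxide (a disguised 1,4-dihydroxy-2-pyridone); C2'=C3' ⇒ aldol condensation of a 3-acetylpyridine 1-oxide with a (6R,8R)-dienal.
2. Key disconnection: the tertiary C–O bond of the cyclohexane ⇒ hydrogen-atom transfer to a 5-(cyclohex-1-enyl)pyridine and O2 capture of the tertiary benzylic radical (Mukaiyama hydration), which sets the 1,4-cis diol in the bond-forming event.
3. Aryl–cyclohexene bond ⇒ Pd-catalysed tosylhydrazone coupling of a 5-bromo-2,4-dialkoxypyridine (from 2,4-difluoropyridine) with silylated 4-hydroxycyclohexanone; the acetyl group enters by ortho-lithiation, the N–O bond by peracid.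
4. Dienal ⇒ two olefinations of (2R,4R)-2,4-dimethylhexan-1-ol, made from but-1-ene, bromoethene and Me3Al by two Zr-catalysed asymmetric carboaluminations.
5. Rings: none is built; the pyridine and cyclohexane rings are bought, joined in the Pd step, and the pyridone is unveiled in the last step.

Assumption: the ring descriptors of the target are read as the 1,4-cis diol ("cis" below means tertiary OH and C4 oxygen on the same face, pyridine ring trans to the C4 oxygen), and (−)-(NMI)2ZrCl2 (NMI = 1-neomenthylindenyl) is taken to give the 2R sense (the (+)-catalyst would be used otherwise).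

## Route

Step 1
Reactants: 1 but-1-ene; 2 bromoethene
Product: 5 (4R)-4-methylhex-1-ene, via (2R)-2-methylbutyl(dimethyl)alane 3 (not isolated), via (2R)-2-methylbutylzinc triflate 4 (not isolated)
Conditions: Me3Al (2 equiv), (−)-(NMI)2ZrCl2 (3 mol %), (MeAlO)n (0.3 equiv), CH2Cl2, 0 °C to rt; evaporate; Zn(OTf)2 (1 equiv), DMF, 70 °C; then 2, PdCl2(DPEphos) (3 mol %), iBu2AlH (6 mol %), DMF, rt
Reagents that add atoms: trimethylaluminium, C[Al](C)C
Why: Zr-catalysed asymmetric carboalumination (Negishi ZACA) adds CH3 to the internal alkene carbon with the 2R sense fixed by the (−)-neomenthylindenyl ligands (about 75–80% ee, amplified statistically in step 2), and the primary alkylalane is then vinylated by Zn-mediated, Pd-catalysed Negishi coupling at a carbon remote from the stereocentre.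

Step 2
Reactants: 5 (4R)-4-methylhex-1-ene
Product: 7 (2R,4R)-2,4-dimethylhexan-1-ol, via (2R,4R)-2,4-dimethylhexyl(dimethyl)alane 6 (not isolated)
Conditions: Me3Al (2 equiv), (−)-(NMI)2ZrCl2 (3 mol %), (MeAlO)n (0.3 equiv), CH2Cl2, 0 °C to rt; evaporate; O2 (1 atm), CH2Cl2, 0 °C to rt; aq. NaOH
Reagents that add atoms: trimethylaluminium, C[Al](C)C; dioxygen, O=O
Why: A second ZACA with the same catalyst enantiomer is catalyst-controlled and sets C2 again in the R sense (2,4-syn), O2 cleaves the C–Al bond to the alcohol without touching C2, and chromatographic removal of the 2,4-anti isomers (which carry almost all of the minor enantiomer from step 1) leaves 7 in ≥95% ee.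

Step 3
Reactants: 7 (2R,4R)-2,4-dimethylhexan-1-ol
Product: 9 (2E,4R,6R)-2,4,6-trimethyloct-2-enal, via (2R,4R)-2,4-dimethylhexanal 8 (not isolated)
Conditions: TEMPO (10 mol %), PhI(OAc)2 (1.1 equiv), CH2Cl2, rt; then Ph3P=C(CH3)CHO (1.5 equiv), toluene, 80 °C
Reagents that add atoms: 2-(triphenylphosphoranylidene)propanal, CC(C=O)=P(c1ccccc1)(c1ccccc1)c1ccccc1
Why: Aminoxyl-catalysed oxidation gives the epimerisable α-methyl aldehyde, which is consumed in the same flask by a Wittig reaction with the formyl-stabilised ylide under neutral conditions, giving the E trisubstituted enal (>95:5) with C4 and C6 untouched.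

Step 4
Reactants: 9 (2E,4R,6R)-2,4,6-trimethyloct-2-enal
Product: 11 (2E,4E,6R,8R)-4,6,8-trimethyldeca-2,4-dienal, via dienyl dioxolane 10 (not isolated)
Conditions: [Bu3PCH2(1,3-dioxolan-2-yl)]Br (1.4 equiv), KOtBu (1.4 equiv), THF, 0 °C to rt; then 1 M HCl, THF, rt
Reagents that add atoms: tributyl(1,3-dioxolan-2-ylmethyl)phosphonium bromide, [Br-].CCCC[P+](CCCC)(CCCC)CC1OCCO1; water, O
Why: Wittig homologation with the tributylphosphonium acetal ylide is E-selective and cannot over-homologate because the new formyl group stays masked as the dioxolane until the acidic work-up, which also equilibrates residual Z isomer to the E,E-dienal.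

Step 5
Reactants: 12 4-hydroxycyclohexan-1-one
Product: 13 4-[(tert-butyldimethylsilyl)oxy]cyclohexan-1-one
Conditions: TBSCl (1.1 equiv), imidazole (2 equiv), DMF, rt
Reagents that add atoms: tert-butyldimethylsilyl chloride, CC(C)(C)[Si](C)(C)Cl
Why: Standard silyl ether formation; the secondary hydroxyl is masked so that only the aldol hydroxyl can be acylated in step 12, and the group falls off with the others in step 13.

Step 6
Reactants: 14 2,4-difluoropyridine
Product: 16 2,4-bis[2-(trimethylsilyl)ethoxy]pyridine, via 2-fluoro-4-[2-(trimethylsilyl)ethoxy]pyridine 15 (not isolated)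
Conditions: Me3SiCH2CH2OH (2.3 equiv), NaH (2.4 equiv), THF, 0 °C to reflux
Reagents that add atoms: 2-(trimethylsilyl)ethanol, C[Si](C)(C)CCO
Why: Two nucleophilic aromatic substitutions (4-F first, then 2-F on heating) place both future pyridone oxygens as fluoride-labile 2-(trimethylsilyl)ethyl ethers.

Step 7
Reactants: 16 2,4-bis[2-(trimethylsilyl)ethoxy]pyridine
Product: 17 5-bromo-2,4-bis[2-(trimethylsilyl)ethoxy]pyridine
Conditions: NBS (1.05 equiv), MeCN, 0 °C to rt, dark
Reagents that add atoms: N-bromosuccinimide, O=C1CCC(=O)N1Br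
Why: Electrophilic aromatic bromination goes to C5, which is para to the 2-alkoxy group, ortho to the 4-alkoxy group and less hindered than C3 between the two ethers.

Step 8
Reactants: 13 4-[(tert-butyldimethylsilyl)oxy]cyclohexan-1-one; 17 5-bromo-2,4-bis[2-(trimethylsilyl)ethoxy]pyridine
Product: 19 5-{4-[(tert-butyldimethylsilyl)oxy]cyclohex-1-en-1-yl}-2,4-bis[2-(trimethylsilyl)ethoxy]pyridine (racemic), via tosylhydrazone 18 (not isolated)
Conditions: 13, TsNHNH2 (1.05 equiv), 1,4-dioxane, 70 °C; then 17, Pd2(dba)3 (2.5 mol %), XPhos (10 mol %), LiOtBu (2.5 equiv), 1,4-dioxane, 100 °C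
Reagents that add atoms: none
Why: Barluenga coupling: base releases the diazoalkane from the tosylhydrazone, the aryl–Pd bromide forms a Pd carbene, and aryl migration followed by β-hydride elimination gives the trisubstituted aryl alkene; the product is racemic, which does not matter because the ring regains its mirror plane in step 10.

Step 9
Reactants: 19 5-{4-[(tert-butyldimethylsilyl)oxy]cyclohex-1-en-1-yl}-2,4-bis[2-(trimethylsilyl)ethoxy]pyridine (racemic); 20 N-methoxy-N-methylacetamide
Product: 22 1-(5-{4-[(tert-butyldimethylsilyl)oxy]cyclohex-1-en-1-yl}-2,4-bis[2-(trimethylsilyl)ethoxy]pyridin-3-yl)ethan-1-one (racemic), via 3-lithiopyridine 21 (not isolated)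
Conditions: n-BuLi (1.15 equiv), TMEDA, THF, −78 to −40 °C; then 20 (1.5 equiv), −78 to 0 °C; aq. NH4Cl
Reagents that add atoms: none
Why: Directed ortho-metalation: C3–H is flanked by two alkoxy groups and is lithiated selectively, and the Weinreb amide stops at the ketone through its chelated tetrahedral adduct.

Step 10
Reactants: 22 1-(5-{4-[(tert-butyldimethylsilyl)oxy]cyclohex-1-en-1-yl}-2,4-bis[2-(trimethylsilyl)ethoxy]pyridin-3-yl)ethan-1-one (racemic)
Product: 24 1-(5-{cis-4-[(tert-butyldimethylsilyl)oxy]-1-hydroxycyclohexyl}-2,4-bis[2-(trimethylsilyl)ethoxy]pyridin-3-yl)ethan-1-one, via tertiary hydroperoxide 23 (not isolated)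
Conditions: Mn(dpm)3 (10 mol %), PhSiH3 (2.5 equiv), O2 (1 atm), iPrOH/CH2Cl2, 0 °C to rt; then PPh3, rt
Reagents that add atoms: dioxygen, O=O
Why: Mukaiyama hydration: hydrogen-atom transfer from a manganese hydride to the alkene gives the tertiary benzylic radical at C1, which O2 captures along the axial trajectory of the chair that keeps the C4 silyloxy group equatorial (the twisted pyridyl group ends equatorial), so the new C–O bond is cis to the C4 oxygen; PPh3 reduces the hydroperoxide and the minor trans isomer is removed by chromatography.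

Step 11
Reactants: 24 1-(5-{cis-4-[(tert-butyldimethylsilyl)oxy]-1-hydroxycyclohexyl}-2,4-bis[2-(trimethylsilyl)ethoxy]pyridin-3-yl)ethan-1-one
Product: 25 3-acetyl-5-{cis-4-[(tert-butyldimethylsilyl)oxy]-1-hydroxycyclohexyl}-2,4-bis[2-(trimethylsilyl)ethoxy]pyridine 1-oxide
Conditions: mCPBA (1.5 equiv), NaHCO3, CH2Cl2, 0 °C to rt
Reagents that add atoms: 3-chloroperoxybenzoic acid, OOC(=O)c1cccc(Cl)c1
Why: Peracid N-oxidation of the pyridine nitrogen, which the 4-alkoxy group keeps nucleophilic enough; the buffered, cold conditions disfavour Baeyer–Villiger oxidation of the hindered aryl ketone and leave the alcohols and silyl groups alone.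

Step 12
Reactants: 25 3-acetyl-5-{cis-4-[(tert-butyldimethylsilyl)oxy]-1-hydroxycyclohexyl}-2,4-bis[2-(trimethylsilyl)ethoxy]pyridine 1-oxide; 11 (2E,4E,6R,8R)-4,6,8-trimethyldeca-2,4-dienal
Product: 29 5-{cis-4-[(tert-butyldimethylsilyl)oxy]-1-hydroxycyclohexyl}-2,4-bis[2-(trimethylsilyl)ethoxy]-3-[(2E,4E,6E,8R,10R)-6,8,10-trimethyldodeca-2,4,6-trienoyl]pyridine 1-oxide, via dilithium enolate alkoxide 26 (not isolated), via aldol adduct 27 (not isolated), via aldol acetate 28 (not isolated)
Conditions: LiN(iPr)2 (2.1 equiv), THF, −78 °C; 11 (1.2 equiv), −78 °C; AcOH (2.2 equiv), −78 to 0 °C; then Ac2O, Et3N, DMAP (cat.), 0 °C; then DBU, rt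
Reagents that add atoms: none
Why: Aldol condensation: the methyl ketone is the only enolisable site, its lithium enolate adds 1,2 to the non-enolisable dienal at −78 °C, and after neutralisation only the secondary aldol hydroxyl is acetylated (the hindered tertiary alcohol is not) and eliminated by DBU (E1cB) to the E enone, without touching C8' or C10'.

Step 13
Reactants: 29 5-{cis-4-[(tert-butyldimethylsilyl)oxy]-1-hydroxycyclohexyl}-2,4-bis[2-(trimethylsilyl)ethoxy]-3-[(2E,4E,6E,8R,10R)-6,8,10-trimethyldodeca-2,4,6-trienoyl]pyridine 1-oxide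
Product: 30 militarinone A
Conditions: Bu4NF (6 equiv), THF, 0 °C to rt, dark; dilute HCl to pH 3
Reagents that add atoms: none
Why: Fluoride-induced desilylation: the silyl ether gives the secondary alcohol and each 2-(trimethylsilyl)ethyl ether fragments to ethene and Me3SiF, releasing the 4-hydroxyl and the 2-oxido N-oxide, which is the 1-hydroxy-2-pyridone after acidification; no acid strong enough to ionise the tertiary carbinol is used.

## Compound list

1 | but-1-ene | C=CCC | starting material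
2 | bromoethene | BrC=C | starting material
3 | (2R)-2-methylbutyl(dimethyl)alane (formed in the flask) | CC[C@@H](C)C[Al](C)C | intermediate
4 | (2R)-2-methylbutylzinc triflate (formed in the flask) | CC[C@@H](C)C[Zn]OS(=O)(=O)C(F)(F)F | intermediate
5 | (4R)-4-methylhex-1-ene | CC[C@@H](C)CC=C | intermediate
6 | (2R,4R)-2,4-dimethylhexyl(dimethyl)alane (formed in the flask) | CC[C@@H](C)C[C@@H](C)C[Al](C)C | intermediate
7 | (2R,4R)-2,4-dimethylhexan-1-ol | CC[C@@H](C)C[C@@H](C)CO | intermediate
8 | (2R,4R)-2,4-dimethylhexanal (formed in the flask) | CC[C@@H](C)C[C@@H](C)C=O | intermediate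
9 | (2E,4R,6R)-2,4,6-trimethyloct-2-enal | CC[C@@H](C)C[C@@H](C)/C=C(C)/C=O | intermediate
10 | 2-[(1E,3E,5R,7R)-3,5,7-trimethylnona-1,3-dien-1-yl]-1,3-dioxolane (formed in the flask, mainly 1E) | CC[C@@H](C)C[C@@H](C)/C=C(C)/C=C/C1OCCO1 | intermediate
11 | (2E,4E,6R,8R)-4,6,8-trimethyldeca-2,4-dienal | CC[C@@H](C)C[C@@H](C)/C=C(C)/C=C/C=O | intermediate
12 | 4-hydroxycyclohexan-1-one | O=C1CCC(O)CC1 | starting material
13 | 4-[(tert-butyldimethylsilyl)oxy]cyclohexan-1-one | CC(C)(C)[Si](C)(C)OC1CCC(=O)CC1 | intermediate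
14 | 2,4-difluoropyridine | Fc1ccnc(F)c1 | starting material
15 | 2-fluoro-4-[2-(trimethylsilyl)ethoxy]pyridine (formed in the flask) | C[Si](C)(C)CCOc1ccnc(F)c1 | intermediate
16 | 2,4-bis[2-(trimethylsilyl)ethoxy]pyridine | C[Si](C)(C)CCOc1ccnc(OCC[Si](C)(C)C)c1 | intermediate
17 | 5-bromo-2,4-bis[2-(trimethylsilyl)ethoxy]pyridine | C[Si](C)(C)CCOc1cc(OCC[Si](C)(C)C)c(Br)cn1 | intermediate
18 | 4-[(tert-butyldimethylsilyl)oxy]cyclohexanone 4-methylbenzenesulfonylhydrazone (formed in the flask) | CC(C)(C)[Si](C)(C)OC1CCC(=NNS(=O)(=O)c2ccc(C)cc2)CC1 | intermediate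
19 | 5-{4-[(tert-butyldimethylsilyl)oxy]cyclohex-1-en-1-yl}-2,4-bis[2-(trimethylsilyl)ethoxy]pyridine (racemic) | C[Si](C)(C)CCOc1cc(OCC[Si](C)(C)C)c(C2=CCC(O[Si](C)(C)C(C)(C)C)CC2)cn1 | intermediate
20 | N-methoxy-N-methylacetamide | CC(=O)N(C)OC | starting material
21 | 3-lithio derivative of 19 (formed in the flask, racemic) | [Li]c1c(OCC[Si](C)(C)C)ncc(C2=CCC(O[Si](C)(C)C(C)(C)C)CC2)c1OCC[Si](C)(C)C | intermediate
22 | 1-(5-{4-[(tert-butyldimethylsilyl)oxy]cyclohex-1-en-1-yl}-2,4-bis[2-(trimethylsilyl)ethoxy]pyridin-3-yl)ethan-1-one (racemic) | CC(=O)c1c(OCC[Si](C)(C)C)ncc(C2=CCC(O[Si](C)(C)C(C)(C)C)CC2)c1OCC[Si](C)(C)C | intermediate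
23 | 1-(5-{cis-4-[(tert-butyldimethylsilyl)oxy]-1-hydroperoxycyclohexyl}-2,4-bis[2-(trimethylsilyl)ethoxy]pyridin-3-yl)ethan-1-one (formed in the flask) | CC(=O)c1c(OCC[Si](C)(C)C)ncc([C@]2(OO)CC[C@@H](O[Si](C)(C)C(C)(C)C)CC2)c1OCC[Si](C)(C)C | intermediate
24 | 1-(5-{cis-4-[(tert-butyldimethylsilyl)oxy]-1-hydroxycyclohexyl}-2,4-bis[2-(trimethylsilyl)ethoxy]pyridin-3-yl)ethan-1-one | CC(=O)c1c(OCC[Si](C)(C)C)ncc([C@]2(O)CC[C@@H](O[Si](C)(C)C(C)(C)C)CC2)c1OCC[Si](C)(C)C | intermediate
25 | 3-acetyl-5-{cis-4-[(tert-butyldimethylsilyl)oxy]-1-hydroxycyclohexyl}-2,4-bis[2-(trimethylsilyl)ethoxy]pyridine 1-oxide | CC(=O)c1c(OCC[Si](C)(C)C)[n+]([O-])cc([C@]2(O)CC[C@@H](O[Si](C)(C)C(C)(C)C)CC2)c1OCC[Si](C)(C)C | intermediate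
26 | dilithium enolate alkoxide of 25 (formed in the flask) | [Li]OC(=C)c1c(OCC[Si](C)(C)C)[n+]([O-])cc([C@]2(O[Li])CC[C@@H](O[Si](C)(C)C(C)(C)C)CC2)c1OCC[Si](C)(C)C | intermediate
27 | aldol adduct: 3-[(4E,6E,8R,10R)-3-hydroxy-6,8,10-trimethyldodeca-4,6-dienoyl] derivative of the pyridine 1-oxide (formed in the flask, both C3' epimers) | CC[C@@H](C)C[C@@H](C)/C=C(C)/C=C/C(O)CC(=O)c1c(OCC[Si](C)(C)C)[n+]([O-])cc([C@]2(O)CC[C@@H](O[Si](C)(C)C(C)(C)C)CC2)c1OCC[Si](C)(C)C | intermediate
28 | 3'-O-acetate of 27 (formed in the flask) | CC[C@@H](C)C[C@@H](C)/C=C(C)/C=C/C(OC(C)=O)CC(=O)c1c(OCC[Si](C)(C)C)[n+]([O-])cc([C@]2(O)CC[C@@H](O[Si](C)(C)C(C)(C)C)CC2)c1OCC[Si](C)(C)C | intermediate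
29 | 5-{cis-4-[(tert-butyldimethylsilyl)oxy]-1-hydroxycyclohexyl}-2,4-bis[2-(trimethylsilyl)ethoxy]-3-[(2E,4E,6E,8R,10R)-6,8,10-trimethyldodeca-2,4,6-trienoyl]pyridine 1-oxide | CC[C@@H](C)C[C@@H](C)/C=C(C)/C=C/C=C/C(=O)c1c(OCC[Si](C)(C)C)[n+]([O-])cc([C@]2(O)CC[C@@H](O[Si](C)(C)C(C)(C)C)CC2)c1OCC[Si](C)(C)C | intermediate
30 | militarinone A, 1,4-dihydroxy-5-(cis-1,4-dihydroxycyclohexyl)-3-[(2E,4E,6E,8R,10R)-6,8,10-trimethyldodeca-2,4,6-trienoyl]pyridin-2(1H)-one | CC[C@@H](C)C[C@@H](C)/C=C(C)/C=C/C=C/C(=O)c1c(O)c([C@]2(O)CC[C@@H](O)CC2)cn(O)c1=O | target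

## Step count and risks

Total step count: 13. Longest linear sequence: 8 steps (14 to 30, steps 6 to 13).

**Step 10 (radical hydration).** The radical capture may give a poor cis/trans ratio, or the peroxyl intermediate may be over-reduced to the alkane. The fallback sets out from 19 and returns at 24, and forms the C–O bond ionically under stereoelectronic control. Oxymercuration of 19 with Hg(OAc)2 in THF/H2O opens the mercurinium ion by anti, trans-diaxial attack of water at the benzylic carbon and gives the organomercury acetate F1. NaBH4/NaOH in the same flask removes mercury and gives the tertiary alcohol F2. The dianion of F2 (n-BuLi, 2.2 equiv, TMEDA, THF) is acetylated at C3 with 20 to give 24.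

**Step 11 (N-oxidation).** The nitrogen lies next to an alkoxy group on an acyl-substituted ring, so oxidation may be slow and Baeyer–Villiger oxidation of the acetyl group may compete. The fallback sets out from 24 and returns at 25, and carries the acyl carbon at the alcohol level through the oxidation. NaBH4 (MeOH, 0 °C) reduces 24 to the 1-hydroxyethyl carbinol F3. mCPBA then oxidises the more nucleophilic nitrogen to the N-oxide carbinol F4. Dess–Martin periodinane (or MnO2), selective for the secondary benzylic carbinol over the tertiary alcohol, restores the ketone and gives 25.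

**Step 12 (aldol condensation).** The enolate of an N-oxide may add poorly, or the acetylation/elimination sequence may disturb the 2-alkoxy N-oxide. The fallback sets out from 25 and returns at 30, and reverses the order of the last two operations. Bu4NF removes the three silicon groups first and gives the free acetyl hydroxypyridone F5. F5 is then condensed with dienal 11 and piperidine (EtOH, 60 °C, dark), the amine-mediated Claisen–Schmidt/Knoevenagel-type condensation known for 3-acetyl-4-hydroxy-2-pyridones, which gives 30 directly. The cost is a possible epimerisation at C8' through dienamine formation.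

Further compounds
F1 | step 10 | [2-{4,6-bis[2-(trimethylsilyl)ethoxy]pyridin-3-yl}-5-[(tert-butyldimethylsilyl)oxy]-2-hydroxycyclohexyl]mercury acetate (Hg trans to the tertiary OH, OH cis to the silyloxy group, racemic) | C[Si](C)(C)CCOc1cc(OCC[Si](C)(C)C)c([C@]2(O)[C@H]([Hg]OC(C)=O)C[C@@H](O[Si](C)(C)C(C)(C)C)CC2)cn1
F2 | step 10 | 1-{4,6-bis[2-(trimethylsilyl)ethoxy]pyridin-3-yl}-cis-4-[(tert-butyldimethylsilyl)oxy]cyclohexan-1-ol | C[Si](C)(C)CCOc1cc(OCC[Si](C)(C)C)c([C@]2(O)CC[C@@H](O[Si](C)(C)C(C)(C)C)CC2)cn1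
F3 | step 11 | 1-(5-{cis-4-[(tert-butyldimethylsilyl)oxy]-1-hydroxycyclohexyl}-2,4-bis[2-(trimethylsilyl)ethoxy]pyridin-3-yl)ethan-1-ol (both carbinol epimers) | CC(O)c1c(OCC[Si](C)(C)C)ncc([C@]2(O)CC[C@@H](O[Si](C)(C)C(C)(C)C)CC2)c1OCC[Si](C)(C)C
F4 | step 11 | 5-{cis-4-[(tert-butyldimethylsilyl)oxy]-1-hydroxycyclohexyl}-3-(1-hydroxyethyl)-2,4-bis[2-(trimethylsilyl)ethoxy]pyridine 1-oxide | CC(O)c1c(OCC[Si](C)(C)C)[n+]([O-])cc([C@]2(O)CC[C@@H](O[Si](C)(C)C(C)(C)C)CC2)c1OCC[Si](C)(C)C
F5 | step 12 | 3-acetyl-1,4-dihydroxy-5-(cis-1,4-dihydroxycyclohexyl)pyridin-2(1H)-one | CC(=O)c1c(O)c([C@]2(O)CC[C@@H](O)CC2)cn(O)c1=O
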